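Watch the plateau. The winter run is this very flask followed so far. The noon run is an earlier flask, colder at 10 °C and charged with less D, 15 mM.

all flasks: G 20 mM
- winter: D 22 mM; Q 1 mM; temperature 25 °C; the very flask that is asked about, followed so far
- noon: D 15 mM; Q 1 mM; temperature 10 °C; run made earlier
- flask: D 22.0 mM; Q 1.00 mM; temperature 25 °C; time 5.0 h

winter run (percent of the G charged)

| time / h | Z / % |
|---|---|
| 0.833 | 36 |
| 1.50 | 46 |
| 2.50 | 54 |
| 3.00 | 55 |

noon run (percent of the G charged)

| time / min | Z / % |
|---|---|
| 10.0 | 2 |
| 25.0 | 2 |
| 50.0 | 11 |
| 120 | 22 |

(standard deviation of a reading: 2 percentage points)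

- Wednesday's: at 5.0 h take out 90% of the Z then present, then wait 5.0 h
- Friday's: at 5.0 h raise the temperature by 20 K, then wait 5.0 h
- Tuesday's: at 5.0 h add D, 100% of the amount charged, then wait 5.0 h
- Thursday's: change nothing and wait 5.0 h more

- Z taken out counts as made
- the analysis behind the earlier runs scatters by 2 percentage points, standard deviation
- steps thought possible: G <-> J; D + J <-> X; G -> Z; Q + J -> E
- additions bring no volume worth counting

- Z, in percent of the G first charged, at 5.0 h
- the option that brings most further Z ("none" if no option brings more than 2 percentage points) (Wednesday's / Friday's / Tuesday's / Thursday's / none)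
- Z present, with what was taken out counted in, in percent of the G first charged, after Wednesday's
- Z present, with what was taken out counted in, in percent of the G first charged, after Tuesday's

Follow one molecule of G in the winter flask. At the fork it goes to Z for good or turns to J, and from J it may stand as X with D or leave as E with Q. The last two winter readings differ by 1 percentage point, less than the scatter of 2 points, so we average them into 54.5%. This is the fork share, the fraction of the G charged that has reached Z once the curve stands flat, a yield on the charge. Q can carry off at most 5.00% of the charge as E, so we book the remaining 40.5% on J and X, whose way to Z leads back through G.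

Was one number enough? Not for time, which needs a clock. Read as a rise towards the fork share, the first winter reading gives 1.30 h⁻¹. That clock predicts 46.7% at 1.50 h, and the reading there is 46%, a gap inside the scatter. At noon it fails: it gives 50.4% at 120 min, where the noon run read 22%. So we take fork share and clock as readings of the winter run, up to 3.00 h.

For this flask at 5.0 h our reckoning gives 54.4%. The curve has flattened, and the steps give Z no way back, so we expect nothing special from Wednesday's and look to Friday's, which changes the temperature, to move the booked share. The forecast stands higher on the first point, at 57.5%; it names Friday's, “so Friday's is the best bet, though this is inferred, not observed”, with 60% after Wednesday's and 58.5% after Tuesday's.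

    G ⇌ J (K = 17.0, k = 1.90 × 10⁻⁴ s⁻¹, Ea = 87.0 kJ mol⁻¹, ΔH = −22.0 kJ mol⁻¹)
    D + J ⇌ X (K = 45.0 M⁻¹, k = 0.0420 M⁻¹ s⁻¹, Ea = 68.0 kJ mol⁻¹, ΔH = −36.0 kJ mol⁻¹)
    G → Z (k = 2.10 × 10⁻⁴ s⁻¹, Ea = 90.0 kJ mol⁻¹)
    Q + J → E (k = 0.270 M⁻¹ s⁻¹, Ea = 57.0 kJ mol⁻¹)
    (constants at 25 °C)

The flask gives 54.2% at 5.00 h, then 56.5% after Wednesday's and 55.9% after Tuesday's. The best option is Friday's, whose 29 points stands far above the 2.3 points of waiting. In this flask at 5.00 h, before any option, J holds 21.9% and X 18.2%, together 40.1% against the booked 40.5%. Carried to the same flask read at 80 min, the fork share with its clock gives 44.9%, and that flask stands at 45.0%.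

The data come from a simulation for substances that don't exist, noise included.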